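**Retrosynthetic overview**
1. Dihydrofuran (last ring): endo-cycloisomerisation of the C16–OH onto a terminal C14≡C15 alkyne under basic conditions.
2. Spiro-tetrahydrofuran (C9–O–C13): 5-exo opening of a catalyst-set (13R)-13,16-epoxide by the 9α-OH, with inversion to 13S.
3. Ring B oxygens: 8β-OAc and 7-oxo from trans-diaxial acetolysis of a 7α,8α-epoxide; C9 carbinol from alkyllithium addition to the epoxy ketone.
4. Ring A onto ring B (key step): copper hydride-catalysed enantioselective reductive aldol cyclisation that desymmetrises a 2,2-disubstituted cyclohexane-1,3-dione and fixes C4 and C10 (C5 is reset later).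
5. Ring B carbons come from resorcinol (hydrogenation, methylation). Ring order: B, A, spiro-tetrahydrofuran, dihydrofuran.

Assumption: names use labdane numbering (C1–C20) with α/β descriptors (β = face of the C10 methyl); purchased reagents and catalysts (chiral ligand, Shi ketone, Burgess reagent, IBX, DMP) are not counted as steps; the target is read as 4S,5S,8R,9S,10S,13S.

**Route**

Step 1
Reactants: 1 resorcinol
Product: 3 2-methylcyclohexane-1,3-dione, via sodium 3-oxocyclohex-1-en-1-olate 2 (not isolated)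
Conditions: H2 (100 bar), Raney Ni, aq NaOH, 50 °C; then MeI, dioxane/H2O, reflux; then HCl
Reagents that add atoms: iodomethane, CI
Why: Partial hydrogenation of the resorcinolate stops at the vinylogous carboxylate (dearomatisation) and the 1,3-dione enolate is then C-methylated at C2 (enolate alkylation); no stereocentre.

Step 2
Reactants: 3 2-methylcyclohexane-1,3-dione; 4 acrolein; 5 ethyl 2-(triphenyl-λ5-phosphanylidene)propanoate
Product: 7 ethyl (2E)-2-methyl-5-(1-methyl-2,6-dioxocyclohexyl)pent-2-enoate, via Michael aldehyde 6 (not isolated)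
Conditions: H2O, rt, 12 h; then 5, CH2Cl2, rt
Reagents that add atoms: none
Why: The acidic dione adds to acrolein in water (Michael addition) and the stabilised ylide then olefinates only the aldehyde with E selectivity (Wittig reaction); the product is still mirror-symmetric at the ring.

Step 3
Reactants: 7 ethyl (2E)-2-methyl-5-(1-methyl-2,6-dioxocyclohexyl)pent-2-enoate
Product: 9 ethyl 5β-hydroxy-4α,10β-dimethyl-9-oxodecalin-4β-carboxylate (cis-fused ketol; OH and angular CH3 and CO2Et all β), via silyl ether 8 (not isolated)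
Conditions: Cu(OAc)2·H2O (5 mol%), DTBM-SEGPHOS (5.5 mol%), (EtO)2MeSiH (2 equiv), THF, 0 °C to rt; then aq citric acid
Reagents that add atoms: none
Why: Proposed new method: a chiral bisphosphine–copper hydride delivers hydride to C3 of the enoate and the resulting copper ester enolate attacks one of the two enantiotopic ring ketones through a closed six-membered (Zimmerman–Traxler) transition state, so ester, new hydroxyl and angular methyl end up mutually cis and C4, C5 and C10 are fixed in one desymmetrising step (ligand antipode chosen for 10S); the closest known reaction type is the copper hydride-catalysed enantioselective domino conjugate reduction–aldol cyclisation of enoate-tethered 2-methylcyclohexane-1,3-diones, extended here to an α-methyl enoate that creates the C4 quaternary carbon.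

Step 4
Reactants: 9 ethyl 5β-hydroxy-4α,10β-dimethyl-9-oxodecalin-4β-carboxylate
Product: 10 ethyl 4α,10β-dimethyl-9-oxo-Δ5(6)-octalin-4β-carboxylate
Conditions: Burgess reagent, toluene, 60 °C
Reagents that add atoms: none
Why: Burgess dehydration (syn elimination through the sulfamate) can only go towards C6 because C4 and C10 are quaternary, and it avoids a free C5 cation that could trigger methyl shifts; the C5 centre is erased on purpose.

Step 5
Reactants: 10 ethyl 4α,10β-dimethyl-9-oxo-Δ5(6)-octalin-4β-carboxylate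
Product: 11 ethyl 4α,10β-dimethyl-9-oxo-5α-decalin-4β-carboxylate (trans-decalin)
Conditions: Mn(dpm)3 (10 mol%), PhSiH3, t-BuOOH, i-PrOH, rt
Reagents that add atoms: none
Why: Hydrogen-atom-transfer hydrogenation (Mukaiyama type) puts a hydrogen atom on C6 and quenches the tertiary C5 radical from the α face under thermodynamic control, giving the trans-fused 5α-H product; ketone and ester are untouched.

Step 6
Reactants: 11 ethyl 4α,10β-dimethyl-9-oxo-5α-decalin-4β-carboxylate
Product: 12 ethyl 4α,8,10β-trimethyl-9-oxo-5α-decalin-4β-carboxylate (C8 epimers)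
Conditions: LDA, THF, −78 °C; MeI
Reagents that add atoms: iodomethane, CI
Why: Only C8 is enolisable (C10 is quaternary, the ester has no α-H), so enolate alkylation gives the 8-methyl ketone; the C8 configuration is irrelevant because it is planarised in step 7.

Step 7
Reactants: 12 ethyl 4α,8,10β-trimethyl-9-oxo-5α-decalin-4β-carboxylate
Product: 13 ethyl 4α,8,10β-trimethyl-9-oxo-5α-octal-7-ene-4β-carboxylate
Conditions: IBX, DMSO/toluene, 75 °C
Reagents that add atoms: none
Why: IBX dehydrogenation of the ketone through its enol gives the conjugated endocyclic 8-methyl-Δ7-enone; no new stereocentre.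

Step 8
Reactants: 13 ethyl 4α,8,10β-trimethyl-9-oxo-5α-octal-7-ene-4β-carboxylate
Product: 14 ethyl 7α,8α-epoxy-4α,8β,10β-trimethyl-9-oxo-5α-decalin-4β-carboxylate
Conditions: 30% H2O2, NaOH, MeOH, 0 °C
Reagents that add atoms: hydrogen peroxide, OO
Why: Weitz–Scheffer nucleophilic epoxidation: hydroperoxide adds axially to C7 from the α face, anti to the angular C10 methyl, and ring closure on the same face gives the 7α,8α-epoxide; the hindered ester survives cold base.

Step 9
Reactants: 15 3-bromobut-3-en-1-ol; 16 ethynyltrimethylsilane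
Product: 17 3-methylidene-5-(trimethylsilyl)pent-4-yn-1-ol
Conditions: Pd(PPh3)2Cl2 (2 mol%), CuI (4 mol%), i-Pr2NH, THF, rt
Reagents that add atoms: none
Why: Sonogashira coupling of the vinyl bromide with the terminal alkyne builds the C11–C16 enyne unit; no stereocentre.

Step 10
Reactants: 17 3-methylidene-5-(trimethylsilyl)pent-4-yn-1-ol
Product: 18 (5-iodo-3-methylidenepent-1-yn-1-yl)trimethylsilane
Conditions: I2, PPh3, imidazole, CH2Cl2, 0 °C
Reagents that add atoms: iodine, II
Why: Appel-type iodination of the primary alcohol by SN2 displacement of the oxyphosphonium; no stereocentre.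

Step 11
Reactants: 18 (5-iodo-3-methylidenepent-1-yn-1-yl)trimethylsilane; 14 ethyl 7α,8α-epoxy-4α,8β,10β-trimethyl-9-oxo-5α-decalin-4β-carboxylate
Product: 20 ethyl 7α,8α-epoxy-9α-hydroxy-15-(trimethylsilyl)labd-13(16)-en-14-yn-19-oate, via alkyllithium 19 (not isolated)
Conditions: t-BuLi (2.1 equiv), Et2O/pentane, −78 °C; then 14, THF, −78 to −40 °C; then H2O
Reagents that add atoms: none
Why: Iodine–lithium exchange then 1,2-addition to the non-enolisable epoxy ketone; the nucleophile enters anti to the epoxide C8–O bond (Felkin–Anh/Cornforth control, reinforced by lithium bridging the carbonyl and epoxide oxygens on the α face), giving the 9α-OH with the side chain β, while the neopentyl axial ester is too hindered to react at −78 °C.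

Step 12
Reactants: 20 ethyl 7α,8α-epoxy-9α-hydroxy-15-(trimethylsilyl)labd-13(16)-en-14-yn-19-oate
Product: 21 7α,8α-epoxy-15-(trimethylsilyl)labd-13(16)-en-14-yne-9α,19-diol
Conditions: LiAlH4, THF, 0 °C to rt; then aq Rochelle salt
Reagents that add atoms: none
Why: LiAlH4 reduction of the ester to the C19 primary alcohol; the rigid epoxide survives because trans-diaxial hydride opening would have to occur at the fully substituted C8 and the cis 9α-alkoxide cannot deliver hydride to its back side.

Step 13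
Reactants: 21 7α,8α-epoxy-15-(trimethylsilyl)labd-13(16)-en-14-yne-9α,19-diol
Product: 22 7α,9α,19-trihydroxy-15-(trimethylsilyl)labd-13(16)-en-14-yn-8β-yl acetate (8α-CH3)
Conditions: glacial AcOH, NaOAc (buffer), 45 °C
Reagents that add atoms: acetic acid, CC(=O)O
Why: Acid-catalysed epoxide acetolysis: acetic acid attacks the tertiary C8 from the β face (Markovnikov and Fürst–Plattner trans-diaxial opening agree), inverting C8 to the 8β-acetate with a 7α-alcohol; the buffered weak acid disfavours semipinacol shift of the hydroxy epoxide.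

Step 14
Reactants: 22 7α,9α,19-trihydroxy-15-(trimethylsilyl)labd-13(16)-en-14-yn-8β-yl acetate
Product: 23 19-[(tert-butyldimethylsilyl)oxy]-7α,9α-dihydroxy-15-(trimethylsilyl)labd-13(16)-en-14-yn-8β-yl acetate
Conditions: TBSCl (1.1 equiv), imidazole, DMF, 0 °C
Reagents that add atoms: tert-butyl(chloro)dimethylsilane, CC(C)(C)[Si](C)(C)Cl
Why: Silyl ether formation selects the primary C19 hydroxyl over the axial secondary 7α-OH next to a quaternary carbon and the tertiary 9α-OH.

Step 15
Reactants: 23 19-[(tert-butyldimethylsilyl)oxy]-7α,9α-dihydroxy-15-(trimethylsilyl)labd-13(16)-en-14-yn-8β-yl acetate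
Product: 24 19-[(tert-butyldimethylsilyl)oxy]-9α-hydroxy-7-oxo-15-(trimethylsilyl)labd-13(16)-en-14-yn-8β-yl acetate
Conditions: DMP, CH2Cl2, rt
Reagents that add atoms: none
Why: Dess–Martin oxidation of the only free secondary alcohol gives the C7 ketone; C8 is quaternary, so the α-acetoxy centre cannot epimerise.

Step 16
Reactants: 24 19-[(tert-butyldimethylsilyl)oxy]-9α-hydroxy-7-oxo-15-(trimethylsilyl)labd-13(16)-en-14-yn-8β-yl acetate
Product: 26 (13S)-19-[(tert-butyldimethylsilyl)oxy]-9α,13-epoxy-16-hydroxy-7-oxo-15-(trimethylsilyl)labd-14-yn-8β-yl acetate, via epoxide 25 (not isolated)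
Conditions: Shi oxazolidinone ketone (30 mol%), Oxone, K2CO3, Bu4NHSO4, DME/aq buffer, −10 °C; then CSA (10 mol%), CH2Cl2, 0 °C
Reagents that add atoms: potassium peroxymonosulfate, [K+].[O-]S(=O)(=O)OO
Why: Shi asymmetric epoxidation (chiral dioxirane; catalyst antipode chosen for the 13R epoxide) followed by acid-catalysed 5-exo-tet opening at the tertiary propargylic C13 by the 9α-OH with inversion sets the 13S spiro centre and frees the C16 alcohol.

Step 17
Reactants: 26 (13S)-19-[(tert-butyldimethylsilyl)oxy]-9α,13-epoxy-16-hydroxy-7-oxo-15-(trimethylsilyl)labd-14-yn-8β-yl acetate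
Product: 27 (13S)-9α,13-epoxy-16,19-dihydroxy-7-oxolabd-14-yn-8β-yl acetate
Conditions: TBAF, AcOH (1:1), THF, 0 °C to rt
Reagents that add atoms: none
Why: Fluoride desilylation cleaves the alkynyl C–Si and the primary O–Si bond in one operation, buffered so the tertiary α-keto acetate is not touched; no stereocentre changes.

Step 18
Reactants: 27 (13S)-9α,13-epoxy-16,19-dihydroxy-7-oxolabd-14-yn-8β-yl acetate
Product: 28 (13S)-9α,13:15,16-diepoxy-19-hydroxy-7-oxolabd-14-en-8β-yl acetate (target)
Conditions: Mo(CO)6 (30 mol%), Me3NO (30 mol%), Et3N/Et2O, rt; chromatography on Et3N-deactivated silica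
Reagents that add atoms: none
Why: Alkynol endo-cycloisomerisation: the terminal alkyne forms a molybdenum vinylidene that the homopropargylic C16–OH attacks at C15 and triethylamine releases the 2,3-dihydrofuran, so the acid-labile enol ether is made last under basic conditions.

**Compound list**
1 | resorcinol | Oc1cccc(O)c1 | starting material
2 | sodium 3-oxocyclohex-1-en-1-olate | [Na+].[O-]C1=CC(=O)CCC1 | intermediate
3 | 2-methylcyclohexane-1,3-dione | CC1C(=O)CCCC1=O | intermediate
4 | acrolein | C=CC=O | starting material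
5 | ethyl 2-(triphenyl-λ5-phosphanylidene)propanoate | CCOC(=O)C(C)=P(c1ccccc1)(c1ccccc1)c1ccccc1 | starting material
6 | 3-(1-methyl-2,6-dioxocyclohexyl)propanal | CC1(CCC=O)C(=O)CCCC1=O | intermediate
7 | ethyl (2E)-2-methyl-5-(1-methyl-2,6-dioxocyclohexyl)pent-2-enoate | CCOC(=O)/C(C)=C/CCC1(C)C(=O)CCCC1=O | intermediate
8 | ethyl 5β-{[diethoxy(methyl)silyl]oxy}-4α,10β-dimethyl-9-oxodecalin-4β-carboxylate | O=C1CCC[C@]2(O[Si](C)(OCC)OCC)[C@@](C)(C(=O)OCC)CCC[C@]12C | intermediate
9 | ethyl 5β-hydroxy-4α,10β-dimethyl-9-oxodecalin-4β-carboxylate | O=C1CCC[C@]2(O)[C@@](C)(C(=O)OCC)CCC[C@]12C | intermediate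
10 | ethyl 4α,10β-dimethyl-9-oxo-Δ5(6)-octalin-4β-carboxylate | O=C1CCC=C2[C@@](C)(C(=O)OCC)CCC[C@]12C | intermediate
11 | ethyl 4α,10β-dimethyl-9-oxo-5α-decalin-4β-carboxylate | O=C1CCC[C@H]2[C@@](C)(C(=O)OCC)CCC[C@]12C | intermediate
12 | ethyl 4α,8,10β-trimethyl-9-oxo-5α-decalin-4β-carboxylate (C8 epimers) | CC1CC[C@H]2[C@@](C)(C(=O)OCC)CCC[C@]2(C)C1=O | intermediate
13 | ethyl 4α,8,10β-trimethyl-9-oxo-5α-octal-7-ene-4β-carboxylate | CC1=CC[C@H]2[C@@](C)(C(=O)OCC)CCC[C@]2(C)C1=O | intermediate
14 | ethyl 7α,8α-epoxy-4α,8β,10β-trimethyl-9-oxo-5α-decalin-4β-carboxylate | C[C@@]12O[C@@H]1C[C@H]3[C@@](C)(C(=O)OCC)CCC[C@]3(C)C2=O | intermediate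
15 | 3-bromobut-3-en-1-ol | OCCC(Br)=C | starting material
16 | ethynyltrimethylsilane | C#C[Si](C)(C)C | starting material
17 | 3-methylidene-5-(trimethylsilyl)pent-4-yn-1-ol | OCCC(=C)C#C[Si](C)(C)C | intermediate
18 | (5-iodo-3-methylidenepent-1-yn-1-yl)trimethylsilane | ICCC(=C)C#C[Si](C)(C)C | intermediate
19 | [3-methylidene-5-(trimethylsilyl)pent-4-yn-1-yl]lithium | [Li]CCC(=C)C#C[Si](C)(C)C | intermediate
20 | ethyl 7α,8α-epoxy-9α-hydroxy-15-(trimethylsilyl)labd-13(16)-en-14-yn-19-oate | C[C@@]12O[C@@H]1C[C@H]3[C@@](C)(C(=O)OCC)CCC[C@]3(C)[C@@]2(O)CCC(=C)C#C[Si](C)(C)C | intermediate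
21 | 7α,8α-epoxy-15-(trimethylsilyl)labd-13(16)-en-14-yne-9α,19-diol | C[C@@]12O[C@@H]1C[C@H]3[C@@](C)(CO)CCC[C@]3(C)[C@@]2(O)CCC(=C)C#C[Si](C)(C)C | intermediate
22 | 7α,9α,19-trihydroxy-15-(trimethylsilyl)labd-13(16)-en-14-yn-8β-yl acetate | CC(=O)O[C@@]1(C)[C@H](O)C[C@H]2[C@@](C)(CO)CCC[C@]2(C)[C@@]1(O)CCC(=C)C#C[Si](C)(C)C | intermediate
23 | 19-[(tert-butyldimethylsilyl)oxy]-7α,9α-dihydroxy-15-(trimethylsilyl)labd-13(16)-en-14-yn-8β-yl acetate | CC(=O)O[C@@]1(C)[C@H](O)C[C@H]2[C@@](C)(CO[Si](C)(C)C(C)(C)C)CCC[C@]2(C)[C@@]1(O)CCC(=C)C#C[Si](C)(C)C | intermediate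
24 | 19-[(tert-butyldimethylsilyl)oxy]-9α-hydroxy-7-oxo-15-(trimethylsilyl)labd-13(16)-en-14-yn-8β-yl acetate | CC(=O)O[C@@]1(C)C(=O)C[C@H]2[C@@](C)(CO[Si](C)(C)C(C)(C)C)CCC[C@]2(C)[C@@]1(O)CCC(=C)C#C[Si](C)(C)C | intermediate
25 | (13R)-19-[(tert-butyldimethylsilyl)oxy]-13,16-epoxy-9α-hydroxy-7-oxo-15-(trimethylsilyl)labd-14-yn-8β-yl acetate | CC(=O)O[C@@]1(C)C(=O)C[C@H]2[C@@](C)(CO[Si](C)(C)C(C)(C)C)CCC[C@]2(C)[C@@]1(O)CC[C@@]1(C#C[Si](C)(C)C)CO1 | intermediate
26 | (13S)-19-[(tert-butyldimethylsilyl)oxy]-9α,13-epoxy-16-hydroxy-7-oxo-15-(trimethylsilyl)labd-14-yn-8β-yl acetate | CC(=O)O[C@@]1(C)C(=O)C[C@H]2[C@@](C)(CO[Si](C)(C)C(C)(C)C)CCC[C@]2(C)[C@@]12CC[C@@](CO)(C#C[Si](C)(C)C)O2 | intermediate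
27 | (13S)-9α,13-epoxy-16,19-dihydroxy-7-oxolabd-14-yn-8β-yl acetate | CC(=O)O[C@@]1(C)C(=O)C[C@H]2[C@@](C)(CO)CCC[C@]2(C)[C@@]12CC[C@@](CO)(C#C)O2 | intermediate
28 | (13S)-9α,13:15,16-diepoxy-19-hydroxy-7-oxolabd-14-en-8β-yl acetate | CC(=O)O[C@@]1(C)C(=O)C[C@H]2[C@@](C)(CO)CCC[C@]2(C)[C@@]12CC[C@@]1(C=COC1)O2 | target

**Totals and risks**
Total step count: 18. Longest linear sequence: 16 (steps 1–8 and 11–18).

Most likely to fail, step 3: the α-methyl enoate may be reduced too slowly (competing ketone hydrosilylation), or the aldol that makes three contiguous fully substituted carbons may not close. The fallback sets out from 3 and comes back at 12. Compound 3 and acrolein 4 are combined as in step 2, but aldehyde 6 is olefinated with ethyl 2-(triphenyl-λ5-phosphanylidene)acetate to give ethyl (2E)-5-(1-methyl-2,6-dioxocyclohexyl)pent-2-enoate F1. The same copper hydride system, now on a β-monosubstituted enoate of the precedented type, gives the silyl ether ethyl 5β-{[diethoxy(methyl)silyl]oxy}-10β-methyl-9-oxodecalin-4β-carboxylate F2 and, after hydrolysis, the ketol ethyl 5β-hydroxy-10β-methyl-9-oxodecalin-4β-carboxylate F3. LDA (3.3 equiv) and excess MeI then methylate the ester dianion anti to the C5 alkoxide (Fráter–Seebach alkylation, 4α-CH3) and the C8 ketone enolate at the same time, giving ethyl 5β-hydroxy-4α,8,10β-trimethyl-9-oxodecalin-4β-carboxylate F4. Burgess dehydration gives ethyl 4α,8,10β-trimethyl-9-oxo-Δ5(6)-octalin-4β-carboxylate F5, and the hydrogenation conditions of step 5 deliver 12.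

Second, step 11: the angular C10 methyl may override the epoxide's directing effect, or the ketone may be too hindered. The fallback sets out from 14 and comes back at 20, and places the C9 oxygen by an epoxidation instead of a carbonyl addition. Compound 14 is methylenated with Ph3P=CH2 to ethyl 7α,8α-epoxy-4α,8β,10β-trimethyl-9-methylidene-5α-decalin-4β-carboxylate F6. mCPBA attacks the exocyclic alkene from the α face, anti to the C10 methyl, giving ethyl 7α,8α:9α,11-diepoxy-4α,8β,10β-trimethyl-5α-decalin-4β-carboxylate F7. Separately, 2-bromoprop-2-en-1-ol and 16 are coupled (Sonogashira) to 2-methylidene-4-(trimethylsilyl)but-3-yn-1-ol F8, which is converted with CBr4/PPh3 to [3-(bromomethyl)but-3-en-1-yn-1-yl]trimethylsilane F9 and then with Mg to bromo[2-methylidene-4-(trimethylsilyl)but-3-yn-1-yl]magnesium F10. CuI-catalysed opening of the spiro-epoxide of F7 at the primary C11 gives 20.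

Third, step 16: the enyne alkene may epoxidise with poor face control, or the hindered tertiary–tertiary ether closure may lose to epoxide rearrangement. The fallback sets out from 24 and comes back at 26, and activates the alkene directly. Compound 24 is cyclised with N-iodosuccinimide (5-exo iodoetherification, Markovnikov) to (13S)-19-[(tert-butyldimethylsilyl)oxy]-9α,13-epoxy-16-iodo-7-oxo-15-(trimethylsilyl)labd-14-yn-8β-yl acetate F11, with the C13 epimers separated by chromatography. The neopentyl iodide is then converted to the alcohol by radical oxygenation (Bu3SnH, air, toluene), which returns 26.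

**Further compounds**
F1 | step 3 | ethyl (2E)-5-(1-methyl-2,6-dioxocyclohexyl)pent-2-enoate | CCOC(=O)/C=C/CCC1(C)C(=O)CCCC1=O
F2 | step 3 | ethyl 5β-{[diethoxy(methyl)silyl]oxy}-10β-methyl-9-oxodecalin-4β-carboxylate | O=C1CCC[C@]2(O[Si](C)(OCC)OCC)[C@@H](C(=O)OCC)CCC[C@]12C
F3 | step 3 | ethyl 5β-hydroxy-10β-methyl-9-oxodecalin-4β-carboxylate | O=C1CCC[C@]2(O)[C@@H](C(=O)OCC)CCC[C@]12C
F4 | step 3 | ethyl 5β-hydroxy-4α,8,10β-trimethyl-9-oxodecalin-4β-carboxylate | CC1CC[C@]2(O)[C@@](C)(C(=O)OCC)CCC[C@]2(C)C1=O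
F5 | step 3 | ethyl 4α,8,10β-trimethyl-9-oxo-Δ5(6)-octalin-4β-carboxylate | CC1CC=C2[C@@](C)(C(=O)OCC)CCC[C@]2(C)C1=O
F6 | step 11 | ethyl 7α,8α-epoxy-4α,8β,10β-trimethyl-9-methylidene-5α-decalin-4β-carboxylate | C[C@@]12O[C@@H]1C[C@H]3[C@@](C)(C(=O)OCC)CCC[C@]3(C)C2=C
F7 | step 11 | ethyl 7α,8α:9α,11-diepoxy-4α,8β,10β-trimethyl-5α-decalin-4β-carboxylate | C[C@@]12O[C@@H]1C[C@H]3[C@@](C)(C(=O)OCC)CCC[C@]3(C)[C@@]24CO4
F8 | step 11 | 2-methylidene-4-(trimethylsilyl)but-3-yn-1-ol | OCC(=C)C#C[Si](C)(C)C
F9 | step 11 | [3-(bromomethyl)but-3-en-1-yn-1-yl]trimethylsilane | BrCC(=C)C#C[Si](C)(C)C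
F10 | step 11 | bromo[2-methylidene-4-(trimethylsilyl)but-3-yn-1-yl]magnesium | Br[Mg]CC(=C)C#C[Si](C)(C)C
F11 | step 16 | (13S)-19-[(tert-butyldimethylsilyl)oxy]-9α,13-epoxy-16-iodo-7-oxo-15-(trimethylsilyl)labd-14-yn-8β-yl acetate | CC(=O)O[C@@]1(C)C(=O)C[C@H]2[C@@](C)(CO[Si](C)(C)C(C)(C)C)CCC[C@]2(C)[C@@]12CC[C@@](CI)(C#C[Si](C)(C)C)O2
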